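## Retrosynthetic overview

1. The ten-membered carbocycle is the last ring formed. It is opened at the Z-C1=C10 enone alkene, which gives ring-closing metathesis of a vinyl ketone with a methallyl group.
2. The C6–C7 bond comes from Barbier coupling of a (5R)-3-(bromomethyl)butenolide with an α-acyloxy aldehyde. This sets C6 and C7 and unveils the α-methylene lactone.
3. In the aldehyde half, the C5–O bond and the whole ester come from enamine-catalysed α-acyloxylation with a bis(epoxyacyl) peroxide (new, key step). C4 comes from an iminium-catalysed Mukaiyama–Michael addition to crotonaldehyde, and the oxirane from Shi epoxidation of ethyl tiglate.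
4. In the butenolide half, C8 comes from a phosphoric-acid-catalysed methallylboration of cinnamaldehyde, followed by acylation and five-ring metathesis.
5. Ring order: oxirane, then butenolide (which becomes the γ-lactone), then the ten-membered ring.

Assumption: the SMILES is taken literally, and germacrane-type locants are used below: C1=C10 Z-alkene, C2 ketone, C4 (S, methyl), C5 (R, ester), C6 (R, OH), C7 (R)/C8 (R) trans-fused lactone, C2′ (S)/C3′ (R) oxirane with its two methyl groups cis (tiglate-derived).

## Route

Step 1
Reactants: 1 ethyl tiglate (ethyl (2E)-2-methylbut-2-enoate)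
Product: 2 ethyl (2S,3R)-2,3-dimethyloxirane-2-carboxylate
Conditions: D-fructose-derived Shi diacetate ketone (4,5-di-O-acetyl-1,2-O-isopropylidene-β-D-erythro-2,3-hexodiulo-2,6-pyranose, 25 mol %), KHSO5 (as 2KHSO5·KHSO4·K2SO4), NaHCO3, MeCN/aq Na2EDTA, 0 °C → rt
Reagents that add atoms: potassium peroxymonosulfate, [K+].[O-]S(=O)(=O)OO
Why: Shi epoxidation, in which the chiral dioxirane of the diacetate ketone (robust enough for electron-poor alkenes) delivers oxygen stereospecifically through a spiro transition state to one face of the E-trisubstituted enoate, setting both oxirane centres (2S,3R, methyl groups cis) as the first stereocentres of this branch.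

Step 2
Reactants: 2 ethyl (2S,3R)-2,3-dimethyloxirane-2-carboxylate
Product: 3 (2S,3R)-2,3-dimethyloxirane-2-carboxylic acid
Conditions: LiOH (1.2 equiv), THF/H2O, 0 °C; then aq KHSO4 to pH 3, 0 °C, used without heating
Reagents that add atoms: lithium hydroxide, [Li+].[OH-]
Why: Ester saponification, in which hydroxide attacks the ester carbonyl faster than the trisubstituted oxirane at 0 °C and the quaternary α-carbon cannot enolise, so both centres are kept.

Step 3
Reactants: 4 S-ethyl thioacetate (S-ethyl ethanethioate)
Product: 5 tert-butyl{[1-(ethylsulfanyl)ethenyl]oxy}dimethylsilane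
Conditions: TBSOTf (1.1 equiv), Et3N (1.3 equiv), CH2Cl2, 0 °C → rt
Reagents that add atoms: tert-butyldimethylsilyl trifluoromethanesulfonate, CC(C)(C)[Si](C)(C)OS(=O)(=O)C(F)(F)F
Why: Soft enolisation with O-silylation, in which the silyl triflate activates the thioester carbonyl so that Et3N removes an α-proton and gives the ketene silyl thioacetal (no stereocentre).

Step 4
Reactants: 5 tert-butyl{[1-(ethylsulfanyl)ethenyl]oxy}dimethylsilane; 6 (E)-crotonaldehyde
Product: 7 S-ethyl (3R)-3-methyl-5-oxopentanethioate
Conditions: (2S,5S)-5-benzyl-2-tert-butyl-3-methylimidazolidin-4-one·Cl3CCO2H (20 mol %), H2O (2 equiv), acetone, −78 °C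
Reagents that add atoms: none
Why: Organocatalytic Mukaiyama–Michael addition, in which iminium activation steers the soft ketene silyl thioacetal to 1,4-addition and the benzyl/tert-butyl groups of the catalyst leave one face of the E-iminium ion open, setting the methyl-bearing centre (3R here, C4 S in the target) as the first stereocentre of this branch.

Step 5
Reactants: 3 (2S,3R)-2,3-dimethyloxirane-2-carboxylic acid (2.4 equiv); 7 S-ethyl (3R)-3-methyl-5-oxopentanethioate
Product: 9 S-ethyl (3S,4R)-4-{[(2S,3R)-2,3-dimethyloxirane-2-carbonyl]oxy}-3-methyl-5-oxopentanethioate, via diacyl peroxide 8 (not isolated)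
Conditions: (i) 3, DCC (2.4 equiv), urea·H2O2 (1.2 equiv), CH2Cl2, −10 → 0 °C, cold filtration, solution never concentrated; (ii) 7, (R)-2-[diphenyl(trimethylsilyloxy)methyl]pyrrolidine (15 mol %), hydroquinone (10 mol %), THF, 0 °C
Reagents that add atoms: urea–hydrogen peroxide, NC(N)=O.OO
Why: Proposed new method: the E-enamine formed from 7 and the (R)-diarylprolinol silyl ether attacks a peroxidic oxygen of 8 (substitution at oxygen) from the face not covered by the CPh2(OTMS) group, the epoxy-carboxylate (a better leaving group than benzoate) departs and iminium hydrolysis releases 9 with C5 set as R under catalyst control and the complete natural ester installed in the same C–O bond formation, the oxiranyl α-carbon (a poor radical and cation) suppressing the decarboxylative homolysis and carboxy inversion that plague other α-branched aliphatic diacyl peroxides; the closest known reaction type is the amine-catalysed asymmetric α-benzoyloxylation of aldehydes with dibenzoyl peroxide, which has not been shown for an aliphatic, functionalised, chiral diacyl peroxide.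

Step 6
Reactants: 9 S-ethyl (3S,4R)-4-{[(2S,3R)-2,3-dimethyloxirane-2-carbonyl]oxy}-3-methyl-5-oxopentanethioate; 10 tributyl(ethenyl)stannane, Bu3SnCH=CH2
Product: 11 (2R,3S)-3-methyl-1,5-dioxohept-6-en-2-yl (2S,3R)-2,3-dimethyloxirane-2-carboxylate
Conditions: Pd2(dba)3 (2.5 mol %), P(2-furyl)3 (20 mol %), CuO2PPh2 (1.2 equiv), BHT (trace), THF/hexanes, rt → 40 °C
Reagents that add atoms: none
Why: Liebeskind–Srogl-type thioester–stannane ketone synthesis, in which zerovalent palladium inserts into the C–S bond once thiophilic monovalent copper binds sulfur and vinyl transfer from tin followed by reductive elimination gives the vinyl ketone under neutral, base-free conditions that spare the aldehyde, its α-centre, the ester and the oxirane.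

Step 7
Reactants: 12 (E)-cinnamaldehyde; 13 2-methylallylboronic acid pinacol ester
Product: 15 (1E,3R)-5-methyl-1-phenylhexa-1,5-dien-3-ol, via pinacol borate ester 14 (not isolated)
Conditions: (R)-TRIP ((R)-3,3′-bis(2,4,6-triisopropylphenyl)-1,1′-binaphthyl-2,2′-diyl hydrogen phosphate, 5 mol %), toluene, −30 °C; aqueous work-up
Reagents that add atoms: none
Why: Chiral-phosphoric-acid-catalysed allylboration, in which the acid hydrogen-bonds to a pinacol oxygen in the closed chair transition state and exposes the Re face of the enal carbonyl, setting the carbinol centre as R (future C8) as the first stereocentre of this branch.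

Step 8
Reactants: 15 (1E,3R)-5-methyl-1-phenylhexa-1,5-dien-3-ol; 16 2-(bromomethyl)acrylic acid
Product: 17 (1E,3R)-5-methyl-1-phenylhexa-1,5-dien-3-yl 2-(bromomethyl)prop-2-enoate
Conditions: DCC (1.2 equiv), DMAP (5 mol %), CH2Cl2, 0 °C
Reagents that add atoms: none
Why: Steglich esterification, which acylates the oxygen without touching the C–O bond of the allylic alcohol, so the R centre is retained and the allylic bromide survives the short, cold reaction.

Step 9
Reactants: 17 (1E,3R)-5-methyl-1-phenylhexa-1,5-dien-3-yl 2-(bromomethyl)prop-2-enoate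
Product: 18 (5R)-3-(bromomethyl)-5-(2-methylprop-2-en-1-yl)furan-2(5H)-one
Conditions: second-generation Grubbs catalyst (5 mol %), CH2Cl2 (0.01 M), reflux
Reagents that add atoms: none
Why: Ring-closing metathesis, in which the ruthenium carbene enters at the styrenyl alkene and closes onto the acrylate to give the five-membered butenolide with loss of styrene, while the methallyl group cannot compete because it could only form a cyclobutene.

Step 10
Reactants: 18 (5R)-3-(bromomethyl)-5-(2-methylprop-2-en-1-yl)furan-2(5H)-one (1.2 equiv); 11 (2R,3S)-3-methyl-1,5-dioxohept-6-en-2-yl (2S,3R)-2,3-dimethyloxirane-2-carboxylate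
Product: 20 (1R,2R,3S)-1-hydroxy-3-methyl-1-[(2R,3R)-4-methylidene-2-(2-methylprop-2-en-1-yl)-5-oxooxolan-3-yl]-5-oxohept-6-en-2-yl (2S,3R)-2,3-dimethyloxirane-2-carboxylate, via allylzinc bromide 19 (not isolated)
Conditions: Zn dust (3 equiv), THF/sat. aq NH4Cl (2:1), 0 °C, 18 added slowly to 11 and Zn
Reagents that add atoms: none
Why: Barbier allylation with a 3-(halomethyl)butenolide, in which 19 is trapped as it forms and reacts at its ring γ-carbon through a chair Zimmerman–Traxler array on the face anti to the C8 methallyl group (C7 R, trans lactone), the ring-locked E-type allyl geometry turns this into the anti crotylation-type C6/C7 relation (C6 R, also the chelation 5,6-syn sense of the aldehyde), the α-acyloxy aldehyde outcompetes the vinyl ketone, and the buffered water protonates the alkoxide before acyl migration or translactonisation.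

Step 11
Reactants: 20 (1R,2R,3S)-1-hydroxy-3-methyl-1-[(2R,3R)-4-methylidene-2-(2-methylprop-2-en-1-yl)-5-oxooxolan-3-yl]-5-oxohept-6-en-2-yl (2S,3R)-2,3-dimethyloxirane-2-carboxylate
Product: 21 (3aR,4R,5R,6S,9Z,11aR)-4-hydroxy-6,10-dimethyl-3-methylidene-2,8-dioxo-2,3,3a,4,5,6,7,8,11,11a-decahydrocyclodeca[b]furan-5-yl (2S,3R)-2,3-dimethyloxirane-2-carboxylate
Conditions: second-generation Hoveyda–Grubbs catalyst (2 × 10 mol %, slow addition), 1,4-benzoquinone (20 mol %), toluene (0.5 mM), 80 °C, argon sparge
Reagents that add atoms: none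
Why: Ring-closing metathesis, in which vinyl ketone plus methallyl is the only productive pairing (the α-methylene lactone could only give an anti-Bredt alkene or a doubly acceptor-substituted eight-ring alkene), the reversible six-membered lactol between the C6 hydroxyl and the C2 ketone folds the chain and brings the ends together, the medium ring accepts the new alkene only with both ring bonds cis (Z), and loss of ethene drives the closure.

## Compound list

1 | ethyl tiglate | CCOC(=O)/C(C)=C/C | starting material
2 | ethyl (2S,3R)-2,3-dimethyloxirane-2-carboxylate | CCOC(=O)[C@@]1(C)O[C@@H]1C | intermediate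
3 | (2S,3R)-2,3-dimethyloxirane-2-carboxylic acid | OC(=O)[C@@]1(C)O[C@@H]1C | intermediate
4 | S-ethyl thioacetate | CCSC(C)=O | starting material
5 | tert-butyl{[1-(ethylsulfanyl)ethenyl]oxy}dimethylsilane | C=C(SCC)O[Si](C)(C)C(C)(C)C | intermediate
6 | (E)-crotonaldehyde | C/C=C/C=O | starting material
7 | S-ethyl (3R)-3-methyl-5-oxopentanethioate | CCSC(=O)C[C@H](C)CC=O | intermediate
8 | bis[(2S,3R)-2,3-dimethyloxirane-2-carbonyl] peroxide (not isolated) | O=C(OOC(=O)[C@@]1(C)O[C@@H]1C)[C@@]2(C)O[C@@H]2C | intermediate
9 | S-ethyl (3S,4R)-4-{[(2S,3R)-2,3-dimethyloxirane-2-carbonyl]oxy}-3-methyl-5-oxopentanethioate | CCSC(=O)C[C@H](C)[C@@H](OC(=O)[C@@]1(C)O[C@@H]1C)C=O | intermediate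
10 | tributyl(ethenyl)stannane | C=C[Sn](CCCC)(CCCC)CCCC | starting material
11 | (2R,3S)-3-methyl-1,5-dioxohept-6-en-2-yl (2S,3R)-2,3-dimethyloxirane-2-carboxylate | C=CC(=O)C[C@H](C)[C@@H](OC(=O)[C@@]1(C)O[C@@H]1C)C=O | intermediate
12 | (E)-cinnamaldehyde | O=C/C=C/c1ccccc1 | starting material
13 | 2-methylallylboronic acid pinacol ester | CC(=C)CB1OC(C)(C)C(C)(C)O1 | starting material
14 | 2-{[(1E,3R)-5-methyl-1-phenylhexa-1,5-dien-3-yl]oxy}-4,4,5,5-tetramethyl-1,3,2-dioxaborolane (not isolated) | CC(=C)C[C@H](/C=C/c1ccccc1)OB1OC(C)(C)C(C)(C)O1 | intermediate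
15 | (1E,3R)-5-methyl-1-phenylhexa-1,5-dien-3-ol | O[C@@H](/C=C/c1ccccc1)CC(C)=C | intermediate
16 | 2-(bromomethyl)acrylic acid | OC(=O)C(=C)CBr | starting material
17 | (1E,3R)-5-methyl-1-phenylhexa-1,5-dien-3-yl 2-(bromomethyl)prop-2-enoate | C=C(CBr)C(=O)O[C@@H](/C=C/c1ccccc1)CC(C)=C | intermediate
18 | (5R)-3-(bromomethyl)-5-(2-methylprop-2-en-1-yl)furan-2(5H)-one | BrCC1=C[C@@H](CC(C)=C)OC1=O | intermediate
19 | {[(5R)-5-(2-methylprop-2-en-1-yl)-2-oxo-2,5-dihydrofuran-3-yl]methyl}zinc bromide (not isolated) | Br[Zn]CC1=C[C@@H](CC(C)=C)OC1=O | intermediate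
20 | seco-triene, trans-β-(hydroxyalkyl)-α-methylene-γ-lactone with vinyl ketone and methallyl ends (4S,5R,6R,7R,8R,2′S,3′R; partly present as its six-membered lactol) | C=CC(=O)C[C@H](C)[C@@H](OC(=O)[C@@]2(C)O[C@@H]2C)[C@H](O)[C@H]1C(=C)C(=O)O[C@@H]1CC(C)=C | intermediate
21 | CNP0227299.4 | C=C1C(=O)O[C@@H]2C/C(C)=C\C(=O)C[C@H](C)[C@@H](OC(=O)[C@@]3(C)O[C@@H]3C)[C@H](O)[C@@H]12 | target

## Step count and risks

Total step count: 11.

Longest linear sequence: 6 steps (1, 2, 5, 6, 10, 11). The branch from 4 through steps 3, 4, 5, 6, 10, 11 has the same length.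

Because three separately made enantioenriched pieces are joined, the minor enantiomers end up as separable diastereomers of 9 and 20.

**Step 5 (the new step).**
- Risks: the aliphatic peroxide 8 may be too slow or may oxidise the amine catalyst. The β-branch of 7 may also erode catalyst control.
- Fallback: known chemistry, sets out from 3 and 7, comes back at 9.
- Acid 3 is converted with 1-chloro-N,N,2-trimethylprop-1-en-1-amine into (2S,3R)-2,3-dimethyloxirane-2-carbonyl chloride F1.
- F1 O-acylates the enol form of 7 (Et3N, DMAP, CH2Cl2) to give S-ethyl (3S,4E)-5-{[(2S,3R)-2,3-dimethyloxirane-2-carbonyl]oxy}-3-methylpent-4-enethioate F2. The Z isomer is removed by chromatography.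
- Shi epoxidation with the enantiomeric (L-fructose series) ketone and KHSO5 gives S-ethyl (3S)-3-[(2S,3S)-3-{[(2S,3R)-2,3-dimethyloxirane-2-carbonyl]oxy}oxiran-2-yl]butanethioate F3.
- Gentle heating in toluene triggers the classical enol ester epoxide rearrangement. The 1,2-acyloxy shift proceeds with inversion at the receiving carbon and gives 9. A free C5 hydroxyl is never exposed next to the thioester.

**Step 10.**
- Risks: the Felkin preference of the α-acyloxy aldehyde opposes the required 5,6-syn outcome. The looser zinc transition state could therefore leak to the C6 epimer, and 19 can also collapse by β-elimination.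
- Fallback: sets out from 18 (with 11), comes back at 20.
- Pd2(dba)3-catalysed borylation of 18 with B2pin2 (toluene, 50 °C) gives (5R)-5-(2-methylprop-2-en-1-yl)-3-[(4,4,5,5-tetramethyl-1,3,2-dioxaborolan-2-yl)methyl]furan-2(5H)-one F4.
- F4 is a stable allylboronate. Warmed with 11 in toluene, it reacts only through the closed chair transition state of allylboration.
- The anti-to-methallyl face selectivity is thereby passed on rigidly to C6 and C7, giving the O6-pinacolboryl ether of 20 F5, which is hydrolysed to 20 on work-up.

**Step 11.**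
- Risks: closing a ten-membered carbocycle at a trisubstituted, electron-poor alkene may give oligomers or no turnover.
- Fallback: sets out from 20, comes back at 21. The enone is taken out of the metathesis event.
- Luche reduction (NaBH4, CeCl3·7H2O, MeOH, −78 °C) converts the vinyl ketone into the C2 allylic alcohol of 20 (epimer mixture) F6.
- The electron-rich allylic alkene of F6 undergoes ring closure with the second-generation Grubbs catalyst (CH2Cl2, 1 mM, reflux) to give the (1(10)Z)-2-hydroxy analogue of 21 (epimer mixture) F7.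
- MnO2 (CH2Cl2, rt) oxidises only the allylic carbinol, leaves the C6 hydroxyl alone and converges both epimers on 21.

## Further compounds

F1 | step 5 | (2S,3R)-2,3-dimethyloxirane-2-carbonyl chloride | ClC(=O)[C@@]1(C)O[C@@H]1C
F2 | step 5 | S-ethyl (3S,4E)-5-{[(2S,3R)-2,3-dimethyloxirane-2-carbonyl]oxy}-3-methylpent-4-enethioate | CCSC(=O)C[C@H](C)/C=C/OC(=O)[C@@]1(C)O[C@@H]1C
F3 | step 5 | S-ethyl (3S)-3-[(2S,3S)-3-{[(2S,3R)-2,3-dimethyloxirane-2-carbonyl]oxy}oxiran-2-yl]butanethioate | CCSC(=O)C[C@H](C)[C@@H]1O[C@H]1OC(=O)[C@@]2(C)O[C@@H]2C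
F4 | step 10 | (5R)-5-(2-methylprop-2-en-1-yl)-3-[(4,4,5,5-tetramethyl-1,3,2-dioxaborolan-2-yl)methyl]furan-2(5H)-one | CC1(C)OB(CC2=C[C@@H](CC(C)=C)OC2=O)OC1(C)C
F5 | step 10 | O6-pinacolboryl ether of 20 | C=CC(=O)C[C@H](C)[C@@H](OC(=O)[C@@]2(C)O[C@@H]2C)[C@H](OB3OC(C)(C)C(C)(C)O3)[C@H]1C(=C)C(=O)O[C@@H]1CC(C)=C
F6 | step 11 | C2 allylic alcohol of 20 (epimer mixture at C2) | C=CC(O)C[C@H](C)[C@@H](OC(=O)[C@@]2(C)O[C@@H]2C)[C@H](O)[C@H]1C(=C)C(=O)O[C@@H]1CC(C)=C
F7 | step 11 | (1(10)Z)-2-hydroxy analogue of 21 (epimer mixture at C2) | C=C1C(=O)O[C@@H]2C/C(C)=C\C(O)C[C@H](C)[C@@H](OC(=O)[C@@]3(C)O[C@@H]3C)[C@H](O)[C@@H]12
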